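**Retrosynthetic overview**

- Target 9 is the centrosymmetric (meso) alpha-truxillic diimide. Both N-acyl 5,6-dihydropyridin-2(1H)-one rings are cut at once at N1–C6 and C4–C5, a two-directional formal [4+2] of an N-acryloyl imide unit N1–C2(=O)–C3=C4 with a two-carbon vinyl donor, which leads back to bis(N-acryloyl) imide 6 and vinyl acetate 7.
- Enabling feature: in each lactam ring N1 (an acidic imide N–H in the precursor), C2=O and C3=C4 form an acrylimide whose C4–H lies cis to C2=O, so one metal can hold N1 and C4 in a five-membered metallacycle. C5–C6 is a bare CH2–CH2 bridge without substituent or stereocentre, and the two rings are related by the inversion centre of the cyclobutane, so one operation closes both.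
- 6 comes from bis(acid chloride) 3 through bis(acyl isocyanate) 5 and acrylic acid 4 (imide formation without base); 3 comes from diacid 2.
- 2 is the head-to-tail topochemical [2+2] photodimer of two molecules of (E)-3,4-dimethoxycinnamic acid 1; this dimerization copies the presumed biosynthetic origin of the cyclobutane and sets all four stereocentres.
- Order of ring formation: cyclobutane first (step 1), then both dihydropyridinone rings together in the last step (step 4).

Key step: step 4

Assumption: 1 is used in its head-to-tail (alpha-type) crystal form; 9 and all cyclobutane intermediates are meso, so each SMILES shows one of two equivalent ways of writing the same achiral compound.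

**Route**

Step 1
Reactants: 1 (E)-3,4-dimethoxycinnamic acid (two molecules)
Product: 2 (1α,2α,3β,4β)-2,4-bis(3,4-dimethoxyphenyl)cyclobutane-1,3-dicarboxylic acid (alpha-truxillic type; each aryl cis to one neighbouring carboxyl and trans to the other)
Conditions: crystalline 1 (alpha-type form), powder suspended in H2O, hν (Hg lamp, Pyrex, λ > 300 nm), 20 °C
Reagents that add atoms: (E)-3,4-dimethoxycinnamic acid (second molecule of 1), COc1ccc(/C=C/C(=O)O)cc1OC
Why: Topochemical [2+2] photocycloaddition (photodimerization) in the crystal, in which two antiparallel inversion-related molecules of 1 with parallel C=C bonds about 4 Å apart should combine to give only the head-to-tail dimer, each aryl staying trans to the carboxyl of its own monomer (E geometry retained) and the crystallographic inversion centre fixing the two new C–C bonds so that all four stereocentres arise in the 1α,2α,3β,4β (meso) arrangement.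

Step 2
Reactants: 2 (1α,2α,3β,4β)-2,4-bis(3,4-dimethoxyphenyl)cyclobutane-1,3-dicarboxylic acid
Product: 3 (1α,2α,3β,4β)-2,4-bis(3,4-dimethoxyphenyl)cyclobutane-1,3-dicarbonyl dichloride
Conditions: (COCl)2, DMF (cat.), CH2Cl2, 0 °C to rt; evaporate
Reagents that add atoms: oxalyl chloride, O=C(Cl)C(Cl)=O
Why: Acid chloride formation through the Vilsmeier-type chloroiminium species runs without base, so the carbonyl-bearing cyclobutane stereocentres should not be enolized.

Step 3
Reactants: 3 (1α,2α,3β,4β)-2,4-bis(3,4-dimethoxyphenyl)cyclobutane-1,3-dicarbonyl dichloride; 4 acrylic acid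
Product: 6 (1α,2α,3β,4β)-N1,N3-diacryloyl-2,4-bis(3,4-dimethoxyphenyl)cyclobutane-1,3-dicarboxamide, via bis(acyl isocyanate) 5 (not isolated)
Conditions: AgOCN (2.2 equiv), toluene, 80 °C, dark; filter under Ar; then 4 (2 equiv), BHT (cat.), 0 to 50 °C
Reagents that add atoms: silver cyanate, [Ag+].[O-]C#N
Why: Acyl substitution of each acid chloride by cyanate from AgOCN gives the acyl isocyanate, to which the carboxylic acid adds to form a mixed carbamic–carboxylic anhydride that transfers the acryloyl group to nitrogen with loss of CO2 (isocyanate–carboxylic acid amidation), all without base so the four stereocentres stay untouched.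

Step 4
Reactants: 6 (1α,2α,3β,4β)-N1,N3-diacryloyl-2,4-bis(3,4-dimethoxyphenyl)cyclobutane-1,3-dicarboxamide; 7 vinyl acetate
Product: 9 1,1'-[(1α,2α,3β,4β)-2,4-bis(3,4-dimethoxyphenyl)cyclobutane-1,3-dicarbonyl]bis(5,6-dihydropyridin-2(1H)-one) (target), via bis[(2Z)-penta-2,4-dienoyl] imide 8 (not isolated)
Conditions: [Cp*RhCl2]2 (5 mol %), AgSbF6 (20 mol %), CsOAc (1 equiv), 7 (10 equiv), BHT (cat.), 1,4-dioxane, 60 °C, then 90 °C
Reagents that add atoms: none
Why: Proposed new method: on each arm the imide N–H is metalated by [Cp*Rh(OAc)]+ and the cis β-vinylic C4–H is cleaved by carboxylate-assisted rhodation (five-membered rhodacycle Rh–N1–C2–C3=C4), vinyl acetate inserts into Rh–C4 and β-acetoxy elimination forms C4–C5 as the (2Z)-penta-2,4-dienoyl imide 8 while regenerating [Cp*Rh(OAc)]+ (trivalent rhodium), so no external oxidant is needed; the closest known reaction types are the [Cp*RhCl2]2-catalysed directed C–H vinylation of arenes with vinyl acetate and the chelation-controlled β-C–H olefination of acrylamides to (2Z)-dienamides, here extended to an imide directing group. The imidate form of 8 is a 1-azatriene (N1=C2–C3=C4–C5=C6) that should close under the acetate base by thermal disrotatory 6π-azaelectrocyclization, in polar terms a 6-endo-trig aza-1,6-addition, which forms N1–C6, and the cyclic dienolate is then protonated at C5 to the conjugated lactam; the closest known reaction type is the one-pot cross-coupling/6π-azaelectrocyclization of 1-azatrienes. Each of the two six-membered rings is therefore closed in the 6-endo mode at N1–C6 after the intermolecular C4–C5 bond formation. No new stereocentre arises, and the four cyclobutane stereocentres meet only a carboxylate base, which should not enolize them. The step needs Z-selective monovinylation (secured by the metallacycle, the remaining C4–H being trans to C2=O and out of reach), N- instead of O-closure (O-closure to a 2H-pyran-2-imine is reversible, N-closure is made irreversible by tautomerization to the amide) and no over-oxidation to a pyridone (the C–O bond of vinyl acetate is the only oxidant present).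

**Compound list**

1 | (E)-3,4-dimethoxycinnamic acid | COc1ccc(/C=C/C(=O)O)cc1OC | starting material
2 | (1α,2α,3β,4β)-2,4-bis(3,4-dimethoxyphenyl)cyclobutane-1,3-dicarboxylic acid | COc1ccc([C@H]2[C@H](C(=O)O)[C@H](c3ccc(OC)c(OC)c3)[C@H]2C(=O)O)cc1OC | intermediate
3 | (1α,2α,3β,4β)-2,4-bis(3,4-dimethoxyphenyl)cyclobutane-1,3-dicarbonyl dichloride | COc1ccc([C@H]2[C@H](C(=O)Cl)[C@H](c3ccc(OC)c(OC)c3)[C@H]2C(=O)Cl)cc1OC | intermediate
4 | acrylic acid | C=CC(=O)O | starting material
5 | (1α,2α,3β,4β)-2,4-bis(3,4-dimethoxyphenyl)cyclobutane-1,3-dicarbonyl diisocyanate | COc1ccc([C@H]2[C@H](C(=O)N=C=O)[C@H](c3ccc(OC)c(OC)c3)[C@H]2C(=O)N=C=O)cc1OC | intermediate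
6 | (1α,2α,3β,4β)-N1,N3-diacryloyl-2,4-bis(3,4-dimethoxyphenyl)cyclobutane-1,3-dicarboxamide | COc1ccc([C@H]2[C@H](C(=O)NC(=O)C=C)[C@H](c3ccc(OC)c(OC)c3)[C@H]2C(=O)NC(=O)C=C)cc1OC | intermediate
7 | vinyl acetate | CC(=O)OC=C | starting material
8 | (1α,2α,3β,4β)-2,4-bis(3,4-dimethoxyphenyl)-N1,N3-bis[(2Z)-penta-2,4-dienoyl]cyclobutane-1,3-dicarboxamide | COc1ccc([C@H]2[C@H](C(=O)NC(=O)/C=C\C=C)[C@H](c3ccc(OC)c(OC)c3)[C@H]2C(=O)NC(=O)/C=C\C=C)cc1OC | intermediate
9 | 1,1'-[(1α,2α,3β,4β)-2,4-bis(3,4-dimethoxyphenyl)cyclobutane-1,3-dicarbonyl]bis(5,6-dihydropyridin-2(1H)-one) | COc1ccc([C@H]2[C@H](C(=O)N3CCC=CC3=O)[C@H](c3ccc(OC)c(OC)c3)[C@H]2C(=O)N2CCC=CC2=O)cc1OC | target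

**Summary and risks**

Total step count: 4. Longest linear sequence: 4 steps (1 → 2 → 3 → 6 → 9).

Steps most likely to fail:

1. Step 4 (Proposed new method). The imidate may hold the [Cp*Rh]2+ fragment as an inert O,O-chelate so that C–H rhodation never starts. The sequence may also stall after vinylation because ring closure of the dienoyl imide is slow or reversible, or the acryloyl groups may oligomerize on heating. The fallback uses known chemistry, the N-acylation of a silylated lactam by an acid chloride; it sets out from 3 and comes back to the route at 9. Commercially available 5,6-dihydropyridin-2(1H)-one is silylated with hexamethyldisilazane to 1-(trimethylsilyl)-5,6-dihydropyridin-2(1H)-one F1. F1 is heated with 3 in toluene at 60 to 80 °C, and N-acylation with loss of chlorotrimethylsilane should give 9 without a base that could epimerize the cyclobutane.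

2. Step 3. The chloride–cyanate exchange may remain incomplete at the hindered acid chloride. The mixed carbamic–carboxylic anhydride may also break down to acrylic anhydride and primary amide instead of transferring the acyl group, or the acrylate may polymerize. The fallback sets out from 3 and comes back at 6. Acrylamide is silylated with hexamethyldisilazane to N-(trimethylsilyl)acrylamide F2, which is acylated by 3 in toluene at 50 °C in the presence of BHT. Loss of chlorotrimethylsilane should give 6.

3. Step 1. The acid may crystallize in a photostable or head-to-head packing, or the lattice may lose its registry during irradiation, so that conversion stops or only E/Z isomerization occurs at the crystal surface. The fallback moves the dimerization to the primary amide, whose hydrogen-bonded ribbons offer a different packing motif; it sets out from 1 and comes back at 5. 1 is converted with oxalyl chloride into (E)-3-(3,4-dimethoxyphenyl)acryloyl chloride F3 and then with aqueous ammonia into (E)-3-(3,4-dimethoxyphenyl)acrylamide F4. Solid-state irradiation of crystalline F4 is expected to give the head-to-tail diamide (1α,2α,3β,4β)-2,4-bis(3,4-dimethoxyphenyl)cyclobutane-1,3-dicarboxamide F5. F5 with oxalyl chloride in refluxing 1,2-dichloroethane should give 5, which is carried on with 4 as in step 3.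

Further compounds
F1 | step 4 | 1-(trimethylsilyl)-5,6-dihydropyridin-2(1H)-one | C[Si](C)(C)N1CCC=CC1=O
F2 | step 3 | N-(trimethylsilyl)acrylamide | C=CC(=O)N[Si](C)(C)C
F3 | step 1 | (E)-3-(3,4-dimethoxyphenyl)acryloyl chloride | COc1ccc(/C=C/C(=O)Cl)cc1OC
F4 | step 1 | (E)-3-(3,4-dimethoxyphenyl)acrylamide | COc1ccc(/C=C/C(=O)N)cc1OC
F5 | step 1 | (1α,2α,3β,4β)-2,4-bis(3,4-dimethoxyphenyl)cyclobutane-1,3-dicarboxamide | COc1ccc([C@H]2[C@H](C(=O)N)[C@H](c3ccc(OC)c(OC)c3)[C@H]2C(=O)N)cc1OC
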